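**Strategy.** Spiro[4.5]decane numbering is used: C1 = CHOH, C2 = CH bearing the triene, C5 = spiro carbon, C6 = C(OH)Me, C9 = alkylidene carbon, C10 = CH bearing the hydroxypropyl chain. The route rests on the C5–C6 disconnection. A keto acid that already holds C10 and the (Z)-enoate is closed by nucleophile-catalysed aldol-lactonisation: one operation makes the cyclohexane, the quaternary C5 and the tertiary carbinol C6, and ties the C6 oxygen to C1 as a β-lactone. It exploits the cis 1,3-relationship of the C6 hydroxyl and C1 across C5–C6. The lactone, absent from the target, is then reduced, and an allene–aldehyde cyclisation builds the cyclopentane.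

Key step: step 14

Remark: the configuration at the carbon α to the future acid in compounds 9–21 is erased in step 14 (it becomes the planar enolate carbon), so partial epimerisation there is of no consequence; it is drawn as formed in step 6.

Step 1
Reactants: 1 pentane-1,5-diol
Product: 2 5-[(tert-butyldiphenylsilyl)oxy]pentan-1-ol
Conditions: NaH (1.0 equiv), THF, 0 to 23 °C; then TBDPSCl
Reagents that add atoms: tert-butyl(chloro)diphenylsilane, CC(C)(C)[Si](Cl)(c1ccccc1)c1ccccc1
Why: The monosodium alkoxide of the symmetrical diol should be silylated once (O-silylation of a mono-alkoxide); no stereocentre is formed.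

Step 2
Reactants: 2 5-[(tert-butyldiphenylsilyl)oxy]pentan-1-ol
Product: 3 5-[(tert-butyldiphenylsilyl)oxy]pentanal
Conditions: TEMPO (cat.), PhI(OAc)2, CH2Cl2, 23 °C
Reagents that add atoms: none
Why: Oxoammonium (TEMPO) oxidation of a primary alcohol should stop at the aldehyde and leave the silyl ether untouched.

Step 3
Reactants: 4 pent-4-yn-1-ol
Product: 5 hexa-4,5-dien-1-ol
Conditions: (CH2O)n, CuI, i-Pr2NH, 1,4-dioxane, reflux
Reagents that add atoms: paraformaldehyde (as formaldehyde), C=O
Why: Crabbé homologation: the copper acetylide gives a Mannich base that undergoes a 1,5-hydride shift to the terminal allene, adding one carbon.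

Step 4
Reactants: 5 hexa-4,5-dien-1-ol
Product: 6 hexa-4,5-dienal
Conditions: TEMPO (cat.), PhI(OAc)2, CH2Cl2, 23 °C
Reagents that add atoms: none
Why: TEMPO oxidation of the primary alcohol to the aldehyde; the allene should be inert to the oxoammonium salt.

Step 5
Reactants: 6 hexa-4,5-dienal
Product: 8 (E)-1-nitrohepta-1,5,6-triene, via nitroaldol 7 (not isolated)
Conditions: MeNO2, KOt-Bu (cat.), THF/t-BuOH, 0 °C; then MsCl, Et3N, CH2Cl2, 0 °C
Reagents that add atoms: nitromethane, C[N+](=O)[O-]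
Why: Henry reaction followed by mesylation and E1cB elimination of the nitroaldol should give the thermodynamically favoured (E)-nitroalkene.

Step 6
Reactants: 3 5-[(tert-butyldiphenylsilyl)oxy]pentanal; 8 (E)-1-nitrohepta-1,5,6-triene
Product: 9 (2S,3S)-2-{3-[(tert-butyldiphenylsilyl)oxy]propyl}-3-(nitromethyl)octa-6,7-dienal
Conditions: (R)-2-[diphenyl(trimethylsilyloxy)methyl]pyrrolidine (10 mol %), PhCO2H (10 mol %), toluene, 0 °C
Reagents that add atoms: none
Why: Enamine-catalysed Michael addition of an aldehyde to a nitroalkene; the (R)-diarylprolinol silyl ether shields one enamine face and the synclinal acyclic transition state should give the syn adduct, which fixes the stereocentre that becomes C10.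

Step 7
Reactants: 9 (2S,3S)-2-{3-[(tert-butyldiphenylsilyl)oxy]propyl}-3-(nitromethyl)octa-6,7-dienal
Product: 10 (3S,4S)-1,1-dibromo-4-(nitromethyl)-3-{3-[(tert-butyldiphenylsilyl)oxy]propyl}nona-1,7,8-triene
Conditions: CBr4, PPh3, Zn, CH2Cl2, 0 °C
Reagents that add atoms: carbon tetrabromide, BrC(Br)(Br)Br
Why: The first stage of the Corey–Fuchs reaction (Wittig-type dibromomethylenation) runs without base, so the α-stereocentre of the aldehyde should not epimerise and the nitro group is untouched.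

Step 8
Reactants: 10 (3S,4S)-1,1-dibromo-4-(nitromethyl)-3-{3-[(tert-butyldiphenylsilyl)oxy]propyl}nona-1,7,8-triene
Product: 12 (3S,4S)-1,1-dibromo-4-(dimethoxymethyl)-3-{3-[(tert-butyldiphenylsilyl)oxy]propyl}nona-1,7,8-triene, via sodium nitronate 11 (not isolated)
Conditions: NaOMe, MeOH, 0 °C; then added to H2SO4/MeOH, −40 °C
Reagents that add atoms: methanol, CO
Why: Nef reaction of the nitronate in acidic methanol should deliver the aldehyde directly as its dimethyl acetal, a form that survives the organolithium and organocopper steps.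

Step 9
Reactants: 12 (3S,4S)-1,1-dibromo-4-(dimethoxymethyl)-3-{3-[(tert-butyldiphenylsilyl)oxy]propyl}nona-1,7,8-triene
Product: 14 methyl (4S,5S)-5-(dimethoxymethyl)-4-{3-[(tert-butyldiphenylsilyl)oxy]propyl}deca-8,9-dien-2-ynoate, via lithium acetylide 13 (not isolated)
Conditions: n-BuLi (2.05 equiv), THF, −78 °C; then ClCO2Me, −78 to 0 °C
Reagents that add atoms: methyl chloroformate, COC(=O)Cl
Why: Second stage of the Corey–Fuchs reaction: bromine–lithium exchange, 1,2-shift to the lithium acetylide and C-acylation should give the ynoate without touching the propargylic stereocentre.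

Step 10
Reactants: 14 methyl (4S,5S)-5-(dimethoxymethyl)-4-{3-[(tert-butyldiphenylsilyl)oxy]propyl}deca-8,9-dien-2-ynoate; 15 2-(2-bromoethyl)-2-methyl-1,3-dioxolane
Product: 18 methyl (2E,4S,5S)-5-(dimethoxymethyl)-2-iodo-3-[2-(2-methyl-1,3-dioxolan-2-yl)ethyl]-4-{3-[(tert-butyldiphenylsilyl)oxy]propyl}deca-2,8,9-trienoate, via Grignard reagent 16 (not isolated), via alkenylcopper 17 (not isolated)
Conditions: 15, Mg, THF; CuBr·SMe2, −78 °C; then 14, −78 °C; then I2 (1.0 equiv), −78 °C
Reagents that add atoms: iodine, II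
Why: syn-Carbocupration of the ynoate places the alkyl group on the β-carbon and copper on the α-carbon on the same side, and iodinolysis at low temperature proceeds with retention, which fixes the alkene geometry (ester cis to the stereogenic carbon).

Step 11
Reactants: 18 methyl (2E,4S,5S)-5-(dimethoxymethyl)-2-iodo-3-[2-(2-methyl-1,3-dioxolan-2-yl)ethyl]-4-{3-[(tert-butyldiphenylsilyl)oxy]propyl}deca-2,8,9-trienoate
Product: 19 methyl (2Z,4S,5S)-5-(dimethoxymethyl)-2-methyl-3-[2-(2-methyl-1,3-dioxolan-2-yl)ethyl]-4-{3-[(tert-butyldiphenylsilyl)oxy]propyl}deca-2,8,9-trienoate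
Conditions: MeZnCl, Pd(PPh3)4 (5 mol %), THF, 50 °C
Reagents that add atoms: methylzinc chloride, C[Zn]Cl
Why: Negishi coupling of the alkenyl iodide proceeds with retention and should give the (Z)-tetrasubstituted enoate with the methyl group cis to the ketal-bearing chain.

Step 12
Reactants: 19 methyl (2Z,4S,5S)-5-(dimethoxymethyl)-2-methyl-3-[2-(2-methyl-1,3-dioxolan-2-yl)ethyl]-4-{3-[(tert-butyldiphenylsilyl)oxy]propyl}deca-2,8,9-trienoate
Product: 20 methyl (2Z,4S,5S)-5-formyl-2-methyl-3-(3-oxobutyl)-4-{3-[(tert-butyldiphenylsilyl)oxy]propyl}deca-2,8,9-trienoate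
Conditions: 2 M HCl, THF, 23 °C
Reagents that add atoms: water, O
Why: Acid hydrolysis removes the dimethyl acetal and the dioxolane, while the TBDPS ether, the allene and the enoate should survive.

Step 13
Reactants: 20 methyl (2Z,4S,5S)-5-formyl-2-methyl-3-(3-oxobutyl)-4-{3-[(tert-butyldiphenylsilyl)oxy]propyl}deca-2,8,9-trienoate
Product: 21 (2S,3S,4Z)-6-methoxy-5-methyl-6-oxo-4-(3-oxobutyl)-2-(penta-3,4-dien-1-yl)-3-{3-[(tert-butyldiphenylsilyl)oxy]propyl}hex-4-enoic acid
Conditions: NaClO2, NaH2PO4, 2-methylbut-2-ene, t-BuOH/H2O, 0 °C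
Reagents that add atoms: sodium chlorite, [Na+].[O-]Cl=O
Why: Pinnick oxidation converts the aldehyde to the acid chemoselectively beside the ketone, the enoate and the allene (hypochlorite is scavenged).

Step 14
Reactants: 21 (2S,3S,4Z)-6-methoxy-5-methyl-6-oxo-4-(3-oxobutyl)-2-(penta-3,4-dien-1-yl)-3-{3-[(tert-butyldiphenylsilyl)oxy]propyl}hex-4-enoic acid
Product: 23 methyl (2Z)-2-[6-methyl-8-oxo-1-(penta-3,4-dien-1-yl)-2-{3-[(tert-butyldiphenylsilyl)oxy]propyl}-7-oxabicyclo[4.2.0]octan-3-ylidene]propanoate (cis-fused β-lactone; silyloxypropyl chain cis to the lactone carbonyl), via mixed anhydride 22 (not isolated)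
Conditions: TsCl, 4-pyrrolidinopyridine, i-Pr2NEt, LiCl, CH2Cl2, slow addition of 21, 23 °C
Reagents that add atoms: none
Why: Tosylation of the acid gives mixed anhydride 22; acyl transfer to 4-pyrrolidinopyridine and deprotonation give an ammonium enolate whose α-carbon (C5) adds to the methyl ketone (C6), and the tertiary aldolate then closes onto the acylammonium carbon and releases the catalyst. The closest known reaction type is the nucleophile-catalysed aldol-lactonisation of keto acids to carbocycle-fused β-lactones, including cases that create a fully substituted α-carbon. The cyclohexane closes by a 6-(enolexo)-exo-trig aldol addition and the β-lactone by a 4-exo-trig acyl substitution. The four-membered ring can only be cis-fused, so the C6 oxygen and C1 are cis whatever the facial course; the face relative to C10 is set by 1,3-allylic strain from the (Z)-ester-bearing exocyclic alkene at C9, which holds the C10 chain pseudo-axial, so that lactone formation on the face that places oxygen, not the C6 methyl, syn-axial to this chain should be preferred. The step needs chemoselectivity for the acid over the ketone and the ester, secured because only the carboxylic acid is activated by TsCl and only the methyl ketone lies within reach for a six-membered ring, and it needs capture of the aldolate before retro-aldol, which the irreversible lactonisation provides.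

Step 15
Reactants: 23 cis-fused β-lactone
Product: 24 (2Z)-2-[4-hydroxy-3-(hydroxymethyl)-4-methyl-3-(penta-3,4-dien-1-yl)-2-{3-[(tert-butyldiphenylsilyl)oxy]propyl}cyclohexylidene]propan-1-ol (4-OH and 3-CH2OH and 2-chain all cis)
Conditions: i-Bu2AlH (excess), CH2Cl2, −78 to 0 °C; Rochelle salt
Reagents that add atoms: none
Why: i-Bu2AlH reduces the strained β-lactone to the 1,3-diol and the conjugated ester to the allylic alcohol by 1,2-addition, without touching the stereocentres, the allene or the silyl ether.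

Step 16
Reactants: 24 triol
Product: 25 (2Z)-2-[3-formyl-4-hydroxy-4-methyl-3-(penta-3,4-dien-1-yl)-2-{3-[(tert-butyldiphenylsilyl)oxy]propyl}cyclohexylidene]propanal
Conditions: TEMPO (cat.), PhI(OAc)2, CH2Cl2, 23 °C
Reagents that add atoms: none
Why: TEMPO oxidation converts both primary alcohols (neopentyl and allylic) to aldehydes, which installs the final (Z)-enal, while the tertiary alcohol cannot react.

Step 17
Reactants: 25 hydroxy dialdehyde
Product: 26 (2Z)-2-[3-formyl-4-methyl-3-(penta-3,4-dien-1-yl)-2-{3-[(tert-butyldiphenylsilyl)oxy]propyl}-4-[(triethylsilyl)oxy]cyclohexylidene]propanal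
Conditions: Et3SiOTf, 2,6-lutidine, CH2Cl2, −78 °C
Reagents that add atoms: triethylsilyl trifluoromethanesulfonate, CC[Si](CC)(CC)OS(=O)(=O)C(F)(F)F
Why: Silylation of the tertiary alcohol blocks retro-aldol cleavage and removes the hydroxyl group as a chelating or hydrogen-bonding partner of the neighbouring aldehyde.

Step 18
Reactants: 26 silyl ether dialdehyde
Product: 29 (2Z)-2-[1-hydroxy-6-methyl-10-{3-[(tert-butyldiphenylsilyl)oxy]propyl}-6-[(triethylsilyl)oxy]-2-[1-(tributylstannyl)ethenyl]spiro[4.5]decan-9-ylidene]propanal (1-OH cis to the 2-alkenyl group; configuration as in the target), via bis-stannane 27 (not isolated), via tin alkoxide 28 (not isolated)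
Conditions: Bu3SnSnBu3, [(C3H5)PdCl]2 (5 mol %), THF, 23 °C; aqueous work-up
Reagents that add atoms: hexabutylditin, CCCC[Sn](CCCC)(CCCC)[Sn](CCCC)(CCCC)CCCC
Why: Palladium-catalysed distannylation of the terminal allene gives an allylstannane that adds to the neighbouring aldehyde through a closed transition state (five-membered ring, alcohol cis to the stannylvinyl group), and with the bulky non-chelating silyloxy group on C6 the aldehyde oxygen should point to the C10 side, which sets C1 and C2 as in the target.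

Step 19
Reactants: 30 prop-2-yn-1-ol; 31 5-bromo-2-methylpent-2-ene
Product: 34 (2Z)-2-(iodomethylidene)-6-methylhept-5-en-1-ol, via Grignard reagent 32 (not isolated), via alkenylmagnesium 33 (not isolated)
Conditions: 31, Mg, THF; then 30, CuI (10 mol %), THF, −10 to 23 °C; then I2, −78 to 0 °C
Reagents that add atoms: iodine, II
Why: Copper-catalysed anti-carbomagnesiation of the magnesium alkoxide of propargyl alcohol gives a cyclic alkenylmagnesium species, and iodinolysis with retention should give the (Z)-iodoalkene with iodine cis to the hydroxymethyl group.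

Step 20
Reactants: 34 (2Z)-2-(iodomethylidene)-6-methylhept-5-en-1-ol
Product: 35 (2Z)-2-(iodomethylidene)-6-methylhept-5-en-1-yl acetate
Conditions: Ac2O, pyridine, DMAP (cat.), CH2Cl2, 0 °C
Reagents that add atoms: acetic anhydride, CC(=O)OC(C)=O
Why: Standard acylation of the primary allylic alcohol.

Step 21
Reactants: 35 (2Z)-2-(iodomethylidene)-6-methylhept-5-en-1-yl acetate; 36 (E)-1,2-bis(tributylstannyl)ethene
Product: 37 (2Z)-6-methyl-2-[(2E)-3-(tributylstannyl)prop-2-en-1-ylidene]hept-5-en-1-yl acetate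
Conditions: PdCl2(MeCN)2 (5 mol %), DMF, 23 °C, excess 36
Reagents that add atoms: none
Why: Stille coupling of the alkenyl iodide with an excess of the bis-stannane couples once, with retention at both alkenes, to give the (1E,3Z)-dienylstannane.

Step 22
Reactants: 37 dienylstannane
Product: 38 (2Z)-2-[(2E)-3-iodoprop-2-en-1-ylidene]-6-methylhept-5-en-1-yl acetate
Conditions: I2 (1.0 equiv), CH2Cl2, 0 °C
Reagents that add atoms: iodine, II
Why: Iododestannylation is an ipso substitution with retention and is much faster than addition of iodine to the trisubstituted alkenes.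

Step 23
Reactants: 29 alkenylstannane; 38 dienyl iodide
Product: 39 target with the primary hydroxyl as tert-butyldiphenylsilyl ether and the tertiary hydroxyl as triethylsilyl ether
Conditions: Pd(PPh3)4 (10 mol %), CuI, CsF, DMF, 23 °C
Reagents that add atoms: none
Why: Copper- and fluoride-assisted Stille coupling joins the two alkenyl partners with retention under neutral conditions that should spare the allylic acetate, the enal and the silyl ethers.

Step 24
Reactants: 39 bis-silyl ether of the target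
Product: 40 CNP0205332.1
Conditions: HF·pyridine, pyridine, THF, 0 to 23 °C
Reagents that add atoms: none
Why: Buffered fluoride cleaves both silyl ethers, while the acetate, the enal and the triene should survive.

**Compound list**

1 | pentane-1,5-diol | OCCCCCO | starting material
2 | 5-[(tert-butyldiphenylsilyl)oxy]pentan-1-ol | OCCCCCO[Si](c1ccccc1)(c1ccccc1)C(C)(C)C | intermediate
3 | 5-[(tert-butyldiphenylsilyl)oxy]pentanal | O=CCCCCO[Si](c1ccccc1)(c1ccccc1)C(C)(C)C | intermediate
4 | pent-4-yn-1-ol | C#CCCCO | starting material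
5 | hexa-4,5-dien-1-ol | C=C=CCCCO | intermediate
6 | hexa-4,5-dienal | C=C=CCCC=O | intermediate
7 | 1-nitrohepta-5,6-dien-2-ol (nitroaldol, racemic) | C=C=CCCC(O)C[N+](=O)[O-] | intermediate (not isolated)
8 | (E)-1-nitrohepta-1,5,6-triene | C=C=CCC/C=C/[N+](=O)[O-] | intermediate
9 | (2S,3S)-2-{3-[(tert-butyldiphenylsilyl)oxy]propyl}-3-(nitromethyl)octa-6,7-dienal | O=C[C@@H](CCCO[Si](c1ccccc1)(c1ccccc1)C(C)(C)C)[C@H](CCC=C=C)C[N+](=O)[O-] | intermediate
10 | (3S,4S)-1,1-dibromo-4-(nitromethyl)-3-{3-[(tert-butyldiphenylsilyl)oxy]propyl}nona-1,7,8-triene | BrC(Br)=C[C@@H](CCCO[Si](c1ccccc1)(c1ccccc1)C(C)(C)C)[C@H](CCC=C=C)C[N+](=O)[O-] | intermediate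
11 | sodium nitronate of 10 | BrC(Br)=C[C@@H](CCCO[Si](c1ccccc1)(c1ccccc1)C(C)(C)C)[C@H](CCC=C=C)C=[N+]([O-])[O-].[Na+] | intermediate (not isolated)
12 | (3S,4S)-1,1-dibromo-4-(dimethoxymethyl)-3-{3-[(tert-butyldiphenylsilyl)oxy]propyl}nona-1,7,8-triene | BrC(Br)=C[C@@H](CCCO[Si](c1ccccc1)(c1ccccc1)C(C)(C)C)[C@H](CCC=C=C)C(OC)OC | intermediate
13 | lithium acetylide derived from 12 | [Li]C#C[C@@H](CCCO[Si](c1ccccc1)(c1ccccc1)C(C)(C)C)[C@H](CCC=C=C)C(OC)OC | intermediate (not isolated)
14 | methyl (4S,5S)-5-(dimethoxymethyl)-4-{3-[(tert-butyldiphenylsilyl)oxy]propyl}deca-8,9-dien-2-ynoate | COC(=O)C#C[C@@H](CCCO[Si](c1ccccc1)(c1ccccc1)C(C)(C)C)[C@H](CCC=C=C)C(OC)OC | intermediate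
15 | 2-(2-bromoethyl)-2-methyl-1,3-dioxolane | CC1(CCBr)OCCO1 | starting material
16 | [2-(2-methyl-1,3-dioxolan-2-yl)ethyl]magnesium bromide | CC1(CC[Mg]Br)OCCO1 | intermediate (not isolated)
17 | α-cuprio enoate from syn-carbocupration of 14 (copper cis to the dioxolanylethyl chain) | COC(=O)/C([Cu])=C(/CCC1(C)OCCO1)[C@@H](CCCO[Si](c2ccccc2)(c2ccccc2)C(C)(C)C)[C@H](CCC=C=C)C(OC)OC | intermediate (not isolated)
18 | methyl (2E,4S,5S)-5-(dimethoxymethyl)-2-iodo-3-[2-(2-methyl-1,3-dioxolan-2-yl)ethyl]-4-{3-[(tert-butyldiphenylsilyl)oxy]propyl}deca-2,8,9-trienoate | COC(=O)/C(I)=C(/CCC1(C)OCCO1)[C@@H](CCCO[Si](c2ccccc2)(c2ccccc2)C(C)(C)C)[C@H](CCC=C=C)C(OC)OC | intermediate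
19 | methyl (2Z,4S,5S)-5-(dimethoxymethyl)-2-methyl-3-[2-(2-methyl-1,3-dioxolan-2-yl)ethyl]-4-{3-[(tert-butyldiphenylsilyl)oxy]propyl}deca-2,8,9-trienoate | COC(=O)/C(C)=C(/CCC1(C)OCCO1)[C@@H](CCCO[Si](c2ccccc2)(c2ccccc2)C(C)(C)C)[C@H](CCC=C=C)C(OC)OC | intermediate
20 | methyl (2Z,4S,5S)-5-formyl-2-methyl-3-(3-oxobutyl)-4-{3-[(tert-butyldiphenylsilyl)oxy]propyl}deca-2,8,9-trienoate | COC(=O)/C(C)=C(/CCC(C)=O)[C@@H](CCCO[Si](c1ccccc1)(c1ccccc1)C(C)(C)C)[C@H](CCC=C=C)C=O | intermediate
21 | (2S,3S,4Z)-6-methoxy-5-methyl-6-oxo-4-(3-oxobutyl)-2-(penta-3,4-dien-1-yl)-3-{3-[(tert-butyldiphenylsilyl)oxy]propyl}hex-4-enoic acid | COC(=O)/C(C)=C(/CCC(C)=O)[C@@H](CCCO[Si](c1ccccc1)(c1ccccc1)C(C)(C)C)[C@H](CCC=C=C)C(=O)O | intermediate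
22 | mixed carboxylic p-toluenesulfonic anhydride of 21 | COC(=O)/C(C)=C(/CCC(C)=O)[C@@H](CCCO[Si](c1ccccc1)(c1ccccc1)C(C)(C)C)[C@H](CCC=C=C)C(=O)OS(=O)(=O)c1ccc(C)cc1 | intermediate (not isolated)
23 | methyl (2Z)-2-[6-methyl-8-oxo-1-(penta-3,4-dien-1-yl)-2-{3-[(tert-butyldiphenylsilyl)oxy]propyl}-7-oxabicyclo[4.2.0]octan-3-ylidene]propanoate (cis-fused; C2 chain cis to the lactone carbonyl) | C=C=CCC[C@@]12[C@H](CCCO[Si](c3ccccc3)(c3ccccc3)C(C)(C)C)/C(=C(/C)C(=O)OC)CC[C@]1(C)OC2=O | intermediate
24 | (2Z)-2-[4-hydroxy-3-(hydroxymethyl)-4-methyl-3-(penta-3,4-dien-1-yl)-2-{3-[(tert-butyldiphenylsilyl)oxy]propyl}cyclohexylidene]propan-1-ol (4-OH, 3-CH2OH and 2-chain all cis) | C=C=CCC[C@@]1(CO)[C@H](CCCO[Si](c2ccccc2)(c2ccccc2)C(C)(C)C)/C(=C(/C)CO)CC[C@]1(C)O | intermediate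
25 | (2Z)-2-[3-formyl-4-hydroxy-4-methyl-3-(penta-3,4-dien-1-yl)-2-{3-[(tert-butyldiphenylsilyl)oxy]propyl}cyclohexylidene]propanal | C=C=CCC[C@@]1(C=O)[C@H](CCCO[Si](c2ccccc2)(c2ccccc2)C(C)(C)C)/C(=C(/C)C=O)CC[C@]1(C)O | intermediate
26 | (2Z)-2-[3-formyl-4-methyl-3-(penta-3,4-dien-1-yl)-2-{3-[(tert-butyldiphenylsilyl)oxy]propyl}-4-[(triethylsilyl)oxy]cyclohexylidene]propanal | C=C=CCC[C@@]1(C=O)[C@H](CCCO[Si](c2ccccc2)(c2ccccc2)C(C)(C)C)/C(=C(/C)C=O)CC[C@]1(C)O[Si](CC)(CC)CC | intermediate
27 | allylic and vinylic bis(tributylstannane) from distannylation of the allene of 26 | CCCC[Sn](CCCC)(CCCC)CC(=CCC[C@@]1(C=O)[C@H](CCCO[Si](c2ccccc2)(c2ccccc2)C(C)(C)C)/C(=C(/C)C=O)CC[C@]1(C)O[Si](CC)(CC)CC)[Sn](CCCC)(CCCC)CCCC | intermediate (not isolated)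
28 | tributyltin alkoxide of 29 | C=C([Sn](CCCC)(CCCC)CCCC)[C@@H]1CC[C@]2([C@H](CCCO[Si](c3ccccc3)(c3ccccc3)C(C)(C)C)/C(=C(/C)C=O)CC[C@]2(C)O[Si](CC)(CC)CC)[C@@H]1O[Sn](CCCC)(CCCC)CCCC | intermediate (not isolated)
29 | (2Z)-2-[1-hydroxy-6-methyl-10-{3-[(tert-butyldiphenylsilyl)oxy]propyl}-6-[(triethylsilyl)oxy]-2-[1-(tributylstannyl)ethenyl]spiro[4.5]decan-9-ylidene]propanal (configuration as in the target) | C=C([Sn](CCCC)(CCCC)CCCC)[C@@H]1CC[C@]2([C@H](CCCO[Si](c3ccccc3)(c3ccccc3)C(C)(C)C)/C(=C(/C)C=O)CC[C@]2(C)O[Si](CC)(CC)CC)[C@@H]1O | intermediate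
30 | prop-2-yn-1-ol | C#CCO | starting material
31 | 5-bromo-2-methylpent-2-ene | CC(C)=CCCBr | starting material
32 | (4-methylpent-3-en-1-yl)magnesium bromide | CC(C)=CCC[Mg]Br | intermediate (not isolated)
33 | alkenylmagnesium alkoxide from anti-carbomagnesiation (magnesium cis to the alkoxymethyl group) | CC(C)=CCC/C(=C/[Mg]Br)CO[Mg]Br | intermediate (not isolated)
34 | (2Z)-2-(iodomethylidene)-6-methylhept-5-en-1-ol | OC/C(CCC=C(C)C)=C\I | intermediate
35 | (2Z)-2-(iodomethylidene)-6-methylhept-5-en-1-yl acetate | CC(=O)OC/C(CCC=C(C)C)=C\I | intermediate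
36 | (E)-1,2-bis(tributylstannyl)ethene | CCCC[Sn](CCCC)(CCCC)/C=C/[Sn](CCCC)(CCCC)CCCC | starting material
37 | (2Z)-6-methyl-2-[(2E)-3-(tributylstannyl)prop-2-en-1-ylidene]hept-5-en-1-yl acetate | CC(=O)OC/C(CCC=C(C)C)=C\C=C\[Sn](CCCC)(CCCC)CCCC | intermediate
38 | (2Z)-2-[(2E)-3-iodoprop-2-en-1-ylidene]-6-methylhept-5-en-1-yl acetate | CC(=O)OC/C(CCC=C(C)C)=C\C=C\I | intermediate
39 | target protected as primary tert-butyldiphenylsilyl ether and tertiary triethylsilyl ether | C=C(/C=C/C=C(/CCC=C(C)C)COC(C)=O)[C@@H]1CC[C@]2([C@H](CCCO[Si](c3ccccc3)(c3ccccc3)C(C)(C)C)/C(=C(/C)C=O)CC[C@]2(C)O[Si](CC)(CC)CC)[C@@H]1O | intermediate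
40 | CNP0205332.1: (2Z)-2-[1,6-dihydroxy-10-(3-hydroxypropyl)-6-methyl-2-{(3E,5Z)-6-(acetoxymethyl)-10-methylundeca-1,3,5,9-tetraen-2-yl}spiro[4.5]decan-9-ylidene]propanal | C=C(/C=C/C=C(/CCC=C(C)C)COC(C)=O)[C@@H]1CC[C@]2([C@H](CCCO)/C(=C(/C)C=O)CC[C@]2(C)O)[C@@H]1O | target

**Summary**

Total step count: 24. Longest linear sequence: 18 steps (steps 3 to 18, then 23 and 24, from pent-4-yn-1-ol).

Steps most likely to fail:

1. Step 14. The hindered acylammonium salt may be deprotonated slowly, so that intermolecular acylation competes, and the C10 stereocentre may discriminate the two faces poorly during the aldol addition. Fallback: from keto aldehyde 20, α-bromination of the branched aldehyde (N-bromosuccinimide, catalytic pyrrolidine) would give the α-bromo aldehyde F1, Pinnick oxidation the α-bromo acid F2 and Me3SiCHN2 the α-bromo ester F3. SmI2 in THF at −78 °C would then reduce the carbon–bromine bond to a samarium enolate that closes onto the methyl ketone in an intramolecular Reformatsky reaction through a metal-bridged chair, giving the β-hydroxy diester F4. Reduction of both esters of F4 with i-Bu2AlH would give triol 24, where the route is rejoined.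

2. Step 18. The allylstannane may attack the wrong face of the neopentyl aldehyde (rotamer control about the C5–C1 bond), or be lost by protodestannylation before it cyclises. Fallback: from silyl ether 26, a copper-catalysed borylative cyclisation (CuCl, 1,3-dimesitylimidazolinium chloride, NaOt-Bu, bis(pinacolato)diboron, THF) would pass through a 2-boryl allylcopper that adds to the aldehyde in a closed six-membered transition state and give the alkenylboronate F5. Suzuki–Miyaura coupling of F5 with iodide 38 (Pd(PPh3)4, TlOEt, THF/H2O) would give 39.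

3. Step 8. The nitronate may solvolyse incompletely, and the strong acid may remove the silyl ether or add methanol to the allene. Fallback: from nitro compound 10, the nitronate (NaOMe) would be reduced with aqueous TiCl3 buffered with NH4OAc, and hydrolysis of the resulting imine would give the aldehyde F6 under nearly neutral conditions. Acetalisation of F6 with HC(OMe)3 and pyridinium p-toluenesulfonate in methanol would give 12.

Further compounds
F1 | step 14 | methyl (2Z,4R)-5-bromo-5-formyl-2-methyl-3-(3-oxobutyl)-4-{3-[(tert-butyldiphenylsilyl)oxy]propyl}deca-2,8,9-trienoate (both epimers at the brominated carbon) | COC(=O)/C(C)=C(/CCC(C)=O)[C@@H](CCCO[Si](c1ccccc1)(c1ccccc1)C(C)(C)C)C(Br)(CCC=C=C)C=O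
F2 | step 14 | α-bromo acid corresponding to F1 | COC(=O)/C(C)=C(/CCC(C)=O)[C@@H](CCCO[Si](c1ccccc1)(c1ccccc1)C(C)(C)C)C(Br)(CCC=C=C)C(=O)O
F3 | step 14 | methyl ester of F2 | COC(=O)/C(C)=C(/CCC(C)=O)[C@@H](CCCO[Si](c1ccccc1)(c1ccccc1)C(C)(C)C)C(Br)(CCC=C=C)C(=O)OC
F4 | step 14 | methyl 2-hydroxy-4-[(2Z)-1-methoxy-1-oxopropan-2-ylidene]-2-methyl-1-(penta-3,4-dien-1-yl)-6-{3-[(tert-butyldiphenylsilyl)oxy]propyl}cyclohexane-1-carboxylate (hydroxyl, ester and chain all cis) | C=C=CCC[C@@]1(C(=O)OC)[C@H](CCCO[Si](c2ccccc2)(c2ccccc2)C(C)(C)C)/C(=C(/C)C(=O)OC)CC[C@]1(C)O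
F5 | step 18 | analogue of 29 with a pinacolboronate in place of the tributylstannyl group | C=C(B1OC(C)(C)C(C)(C)O1)[C@@H]1CC[C@]2([C@H](CCCO[Si](c3ccccc3)(c3ccccc3)C(C)(C)C)/C(=C(/C)C=O)CC[C@]2(C)O[Si](CC)(CC)CC)[C@@H]1O
F6 | step 8 | (2S,3S)-3-(2,2-dibromoethenyl)-2-(penta-3,4-dien-1-yl)-6-[(tert-butyldiphenylsilyl)oxy]hexanal | BrC(Br)=C[C@@H](CCCO[Si](c1ccccc1)(c1ccccc1)C(C)(C)C)[C@H](CCC=C=C)C=O
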